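**Plan**

1. Carotane numbering is used: C1 angular C–CH3, C2/C3 CH2, C4 CH–iPr, C5 angular C–OH, then C6 (CH2), C7 (CH–O-veratroyl), C8 (C–CH3)=C9 and C10 (CH2) round the seven-membered ring.
2. Retrosynthesis cuts the C7–O acyl bond and the C8–CH3 bond, takes a carbonyl back to C10, re-closes C6–C10 in the aldol sense to a cyclobutane, then cuts C1–C10 and C5–C6 ([2+2]). Ring A is cut at C1=C2 (metathesis), C1–C5 (ketone synthesis) and C3–C4 (enolate allylation).
3. Forward: ring A is made first (cyclopentenone, then its C1=C5 silyl enol ether). The cyclobutane is closed by enone photocycloaddition with 3-acetoxycyclopentenone, and retro-aldol cleavage of C6–C10 opens it to the seven-membered ring as a 7,10-dione. C10 is then deoxygenated, C8 methylated, C7 reduced and acylated.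
4. Enabling feature: C1–CH3, C5–OH and C4–iPr lie on one face of the cyclopentane, so both seven-ring bonds (C1–C10, C5–C6) leave from the other face, as in a cyclobutane cis-fused to a C1=C5 enol ether. The 1,3-relationship C5–O/C7–O is an aldol pattern, and C7/C10 map onto cyclopentane-1,3-dione.
5. Stereochemistry: C4 comes from an Evans allylation; C1 and C5 from addition anti to the C4 isopropyl group in the photocycloaddition; C7 from reduction directed by the C5 hydroxyl (1,3-anti).

Key step: step 9

Assumption: the target is read as 1R,4R,5S,7R (CH3, OH, iPr cis; C7–O trans to C5–OH); "hydroazulene" below means the cis-fused bicyclo[5.3.0]decane skeleton with carotane locants; MeZnCl (THF solution) and Me4NBH(OAc)3 are taken as commercial.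

**Step 1**
Reactants: 1 (R)-4-benzyloxazolidin-2-one; 2 3-methylbutanoyl chloride
Product: 3 (R)-4-benzyl-3-(3-methylbutanoyl)oxazolidin-2-one
Conditions: Et3N, DMAP (cat.), CH2Cl2, 0 °C → rt
Reagents that add atoms: none
Why: DMAP-catalysed N-acylation of the oxazolidinone by the acid chloride attaches the auxiliary without touching its stereocentre.

**Step 2**
Reactants: 3 (R)-4-benzyl-3-(3-methylbutanoyl)oxazolidin-2-one; 4 allyl iodide
Product: 6 (R)-4-benzyl-3-[(R)-2-isopropylpent-4-enoyl]oxazolidin-2-one, via sodium (Z)-enolate 5 (not isolated)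
Conditions: NaHMDS, THF, −78 °C; then 4, −78 → −40 °C
Reagents that add atoms: none
Why: Evans alkylation: the chelated (Z)-enolate is allylated on the face opposite the benzyl group of the (R)-auxiliary, which sets carotane C4 as R.

**Step 3**
Reactants: 6 (R)-4-benzyl-3-[(R)-2-isopropylpent-4-enoyl]oxazolidin-2-one
Product: 8 (R)-2-isopropylpent-4-enoic acid, via lithium peroxycarboxylate 7 (not isolated)
Conditions: LiOH, H2O2, THF/H2O, 0 °C; Na2SO3; then HCl
Reagents that add atoms: hydrogen peroxide, OO
Why: Hydroperoxide cleaves the exocyclic imide carbonyl selectively (LiOOH auxiliary removal) and sulfite reduces the peracid, without epimerising the α-carbon.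

**Step 4**
Reactants: 8 (R)-2-isopropylpent-4-enoic acid
Product: 10 (R)-N-methoxy-N-methyl-2-isopropylpent-4-enamide, via acid chloride 9 (not isolated)
Conditions: (COCl)2, DMF (cat.), CH2Cl2, 0 °C → rt; then MeNH(OMe)·HCl, pyridine, 0 °C
Reagents that add atoms: N,O-dimethylhydroxylamine hydrochloride, CNOC.Cl
Why: Weinreb amide formation through the acid chloride is a routine amidation of an α-branched acid, and pyridine as base keeps ketene formation (hence epimerisation) low.

**Step 5**
Reactants: 10 (R)-N-methoxy-N-methyl-2-isopropylpent-4-enamide; 11 isopropenylmagnesium bromide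
Product: 12 (R)-4-isopropyl-2-methylhepta-1,6-dien-3-one
Conditions: THF, 0 °C → rt; aqueous work-up
Reagents that add atoms: none
Why: Weinreb ketone synthesis: the magnesium chelate of the tetrahedral adduct stops at mono-addition and shields the α-stereocentre until work-up.

**Step 6**
Reactants: 12 (R)-4-isopropyl-2-methylhepta-1,6-dien-3-one
Product: 13 (R)-5-isopropyl-2-methylcyclopent-2-en-1-one
Conditions: Grubbs II (3 mol%), CH2Cl2, 40 °C
Reagents that add atoms: none
Why: Ring-closing metathesis between the terminal alkene and the 1,1-disubstituted enone alkene closes the five-membered ring as a trisubstituted cyclopentenone with loss of ethylene.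

**Step 7**
Reactants: 13 (R)-5-isopropyl-2-methylcyclopent-2-en-1-one
Product: 14 (R)-triethyl[(5-isopropyl-2-methylcyclopent-1-en-1-yl)oxy]silane
Conditions: Et3SiH, RhCl(PPh3)3 (1 mol%), toluene, 55 °C
Reagents that add atoms: triethylsilane, CC[SiH](CC)CC
Why: Rhodium-catalysed 1,4-hydrosilylation of an enone with a monohydrosilane gives the C1=C5 silyl enol ether regiospecifically under neutral conditions, so the C4 stereocentre is not epimerised.

**Step 8**
Reactants: 15 cyclopentane-1,3-dione
Product: 16 3-acetoxycyclopent-2-en-1-one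
Conditions: AcCl, pyridine, CH2Cl2, 0 °C
Reagents that add atoms: acetyl chloride, CC(Cl)=O
Why: O-acylation of the enol of a cyclic 1,3-dione gives the β-acyloxy enone chromophore.

**Step 9**
Reactants: 14 (R)-triethyl[(5-isopropyl-2-methylcyclopent-1-en-1-yl)oxy]silane; 16 3-acetoxycyclopent-2-en-1-one
Product: 17 cis-anti-cis tricyclic photoadduct (C10 acetate and C5 triethylsilyl ether on the cyclobutane C1–C5–C6–C10)
Conditions: hν (medium-pressure Hg lamp, Pyrex, λ > 300 nm), degassed CH2Cl2, −20 °C; 16 added in portions
Reagents that add atoms: none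
Why: Enone–alkene [2+2] photocycloaddition as in the de Mayo reaction: n→π* excitation of 16 and intersystem crossing give the triplet enone, which adds to ground-state 14 to form a triplet 1,4-biradical that closes after spin inversion. The one new ring is the cyclobutane C1–C5–C6–C10, closed stepwise (radical addition, then radical–radical coupling to the four-membered ring) and necessarily cis-fused to both five-membered rings. C1 and C5 are set by attack on the enol ether face opposite the C4 isopropyl group (the allylic stereocentre next to C5), which leaves CH3, OSiEt3 and iPr cis; C6 and C10 follow from the cis fusion with the two five-membered rings anti, and both are erased in step 10, so their epimers converge. The step needs the orientation in which the oxygen-bearing carbon C5 bonds to the enone α-carbon (C6) and C1 to the acetoxy-bearing carbon (C10), which is opposite to the polar preference usual for enol ethers. What should secure it is the closure step: the other orientation would have to join the two oxygenated quaternary carbons C5 (bulky OSiEt3, flanked by iPr) and C10, a biradical expected to revert, whereas here the crowded C5 bonds to the only CH of the enone. Triethylsilyl rather than trimethylsilyl is chosen to sharpen this bias and to carry the C5 oxygen through the later steps; a wrong-way adduct would give a constitutionally different dione in step 10 and be removed there.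

**Step 10**
Reactants: 17 cis-anti-cis tricyclic photoadduct
Product: 19 5-(triethylsilyloxy)hydroazulene-7,10-dione, via cyclobutanol 18 (not isolated)
Conditions: K2CO3 (0.2 equiv), MeOH, 0 °C
Reagents that add atoms: none
Why: De Mayo retro-aldol: methanolysis of the tertiary acetate gives a cyclobutanolate β to the C7 ketone, and strain-driven cleavage of C6–C10 opens the bicyclo[3.2.0]heptanone to the cycloheptane-1,4-dione while the hindered tertiary silyl ether survives the mild base.

**Step 11**
Reactants: 19 5-(triethylsilyloxy)hydroazulene-7,10-dione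
Product: 20 7,7-ethylenedioxy-5-(triethylsilyloxy)hydroazulen-10-one
Conditions: TMSOCH2CH2OTMS, TMSOTf (cat.), CH2Cl2, −78 → −40 °C; pyridine quench
Reagents that add atoms: 1,2-bis(trimethylsilyloxy)ethane, C[Si](C)(C)OCCO[Si](C)(C)C
Why: Noyori ketalisation under aprotic conditions protects the less hindered C7 ketone (two α-CH2 groups) in preference to the C10 ketone next to quaternary C1 and leaves the silyl ether intact.

**Step 12**
Reactants: 20 7,7-ethylenedioxy-5-(triethylsilyloxy)hydroazulen-10-one
Product: 22 C9=C10 enol triflate, via potassium enolate 21 (not isolated)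
Conditions: KHMDS, THF, −78 °C; PhNTf2, −78 → 0 °C
Reagents that add atoms: N-phenylbis(trifluoromethanesulfonimide), O=S(=O)(N(c1ccccc1)S(=O)(=O)C(F)(F)F)C(F)(F)F
Why: The C10 ketone can enolise only toward C9 because C1 is quaternary, so kinetic deprotonation and O-sulfonylation give a single enol triflate.

**Step 13**
Reactants: 22 C9=C10 enol triflate
Product: 23 7,7-ethylenedioxy-5-(triethylsilyloxy)hydroazul-9-ene
Conditions: Pd(OAc)2 (cat.), PPh3, Bu3N, HCO2H, DMF, 60 °C
Reagents that add atoms: none
Why: Palladium-catalysed formate reduction of an enol triflate (oxidative addition, hydride transfer from formate, reductive elimination) replaces OTf by H, and the amine-buffered medium spares ketal and silyl ether.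

**Step 14**
Reactants: 23 7,7-ethylenedioxy-5-(triethylsilyloxy)hydroazul-9-ene
Product: 25 5-(triethylsilyloxy)hydroazul-8-en-7-one, via β,γ-enone 24 (not isolated)
Conditions: PPTS, acetone/H2O, 55 °C; then DBU (cat.), CH2Cl2, rt
Reagents that add atoms: water, O
Why: Mild acid-catalysed ketal hydrolysis frees the C7 ketone, and base-catalysed isomerisation through the dienolate moves the alkene into conjugation; deprotonation at the doubly activated C8 is much faster than at C6, so β-elimination of the silyloxy group is not expected.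

**Step 15**
Reactants: 25 5-(triethylsilyloxy)hydroazul-8-en-7-one
Product: 26 8-iodo-5-(triethylsilyloxy)hydroazul-8-en-7-one
Conditions: I2, pyridine/CH2Cl2, 0 °C → rt
Reagents that add atoms: iodine, II
Why: α-Iodination of a cyclic enone by the pyridine/iodine addition–elimination sequence functionalises C8 only, and any residual deconjugated isomer is drained through the conjugated enone under the amine base.

**Step 16**
Reactants: 26 8-iodo-5-(triethylsilyloxy)hydroazul-8-en-7-one
Product: 27 8-methyl-5-(triethylsilyloxy)hydroazul-8-en-7-one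
Conditions: MeZnCl, Pd(PPh3)4 (5 mol%), THF, 40 °C
Reagents that add atoms: methylzinc chloride, C[Zn]Cl
Why: Negishi coupling of the α-iodoenone with a methylzinc reagent installs the C8 methyl under non-basic conditions that do not threaten the β-silyloxy ketone.

**Step 17**
Reactants: 27 8-methyl-5-(triethylsilyloxy)hydroazul-8-en-7-one
Product: 28 5-hydroxy-8-methylhydroazul-8-en-7-one
Conditions: HF·pyridine, pyridine/THF, 0 °C → rt
Reagents that add atoms: none
Why: Buffered fluoride cleaves the tertiary triethylsilyl ether (Si–F bond formation) without the strong base that would trigger retro-aldol cleavage of the β-hydroxy enone.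

**Step 18**
Reactants: 28 5-hydroxy-8-methylhydroazul-8-en-7-one
Product: 29 8-methylhydroazul-8-ene-5,7-diol (7-OH trans to 5-OH)
Conditions: Me4NBH(OAc)3, MeCN/AcOH, −20 °C
Reagents that add atoms: none
Why: Evans–Saksena reduction: the C5 hydroxyl binds the triacetoxyborohydride and delivers hydride to the C7 carbonyl face on which it sits, so the new C7–OH is trans to C5–OH (1,3-anti), and the delivery is 1,2 rather than conjugate.

**Step 19**
Reactants: 29 8-methylhydroazul-8-ene-5,7-diol; 30 3,4-dimethoxybenzoyl chloride
Product: 31 CNP0196585.1 (5-hydroxycarot-8-en-7-yl 3,4-dimethoxybenzoate)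
Conditions: pyridine, DMAP (cat.), CH2Cl2, 0 °C → rt
Reagents that add atoms: none
Why: DMAP-catalysed acylation esterifies the secondary allylic C7 alcohol selectively, the hindered tertiary C5 alcohol being inert under these conditions.

**Compound list**

1 | (R)-4-benzyloxazolidin-2-one | O=C1N[C@H](Cc2ccccc2)CO1 | starting material
2 | 3-methylbutanoyl chloride | CC(C)CC(Cl)=O | starting material
3 | (R)-4-benzyl-3-(3-methylbutanoyl)oxazolidin-2-one | CC(C)CC(=O)N1[C@H](Cc2ccccc2)COC1=O | intermediate
4 | allyl iodide (3-iodoprop-1-ene) | C=CCI | starting material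
5 | sodium (Z)-enolate of 3 | CC(C)/C=C(\[O-])N1[C@H](Cc2ccccc2)COC1=O.[Na+] | intermediate
6 | (R)-4-benzyl-3-[(R)-2-isopropylpent-4-enoyl]oxazolidin-2-one | C=CC[C@H](C(C)C)C(=O)N1[C@H](Cc2ccccc2)COC1=O | intermediate
7 | lithium (R)-2-isopropylpent-4-eneperoxoate | C=CC[C@H](C(C)C)C(=O)O[O-].[Li+] | intermediate
8 | (R)-2-isopropylpent-4-enoic acid | C=CC[C@H](C(C)C)C(=O)O | intermediate
9 | (R)-2-isopropylpent-4-enoyl chloride | C=CC[C@H](C(C)C)C(Cl)=O | intermediate
10 | (R)-N-methoxy-N-methyl-2-isopropylpent-4-enamide | C=CC[C@H](C(C)C)C(=O)N(C)OC | intermediate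
11 | isopropenylmagnesium bromide | CC(=C)[Mg]Br | starting material
12 | (R)-4-isopropyl-2-methylhepta-1,6-dien-3-one | C=CC[C@H](C(C)C)C(=O)C(C)=C | intermediate
13 | (R)-5-isopropyl-2-methylcyclopent-2-en-1-one | CC(C)[C@H]1CC=C(C)C1=O | intermediate
14 | (R)-triethyl[(5-isopropyl-2-methylcyclopent-1-en-1-yl)oxy]silane (C1=C5 enol ether, 4R) | CC(C)[C@H]1CCC(C)=C1O[Si](CC)(CC)CC | intermediate
15 | cyclopentane-1,3-dione | O=C1CCC(=O)C1 | starting material
16 | 3-acetoxycyclopent-2-en-1-one | CC(=O)OC1=CC(=O)CC1 | intermediate
17 | tricyclic photoadduct: cyclobutane C1–C5–C6–C10 cis-fused to ring A and to the cyclopentanone C6–C7(=O)–C8–C9–C10, five-membered rings anti; 10-OAc, 5-OSiEt3, 1-CH3, 4-iPr (CH3, OSiEt3, iPr cis) | O=C1CC[C@@]2(OC(C)=O)[C@@H]1[C@]3(O[Si](CC)(CC)CC)[C@@H](C(C)C)CC[C@]23C | intermediate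
18 | corresponding C10 cyclobutanol (same skeleton as 17, 10-OH) | O=C1CC[C@@]2(O)[C@@H]1[C@]3(O[Si](CC)(CC)CC)[C@@H](C(C)C)CC[C@]23C | intermediate
19 | 1-methyl-4-isopropyl-5-(triethylsilyloxy)bicyclo[5.3.0]decane-7,10-dione (carotane locants; cis-fused; CH3, OSiEt3, iPr cis) | O=C1C[C@]2(O[Si](CC)(CC)CC)[C@@H](C(C)C)CC[C@]2(C)C(=O)CC1 | intermediate
20 | 7,7-ethylenedioxy derivative of 19 (C10 ketone free) | O1CCOC12C[C@]3(O[Si](CC)(CC)CC)[C@@H](C(C)C)CC[C@]3(C)C(=O)CC2 | intermediate
21 | potassium C9=C10 enolate of 20 | O1CCOC12C[C@]3(O[Si](CC)(CC)CC)[C@@H](C(C)C)CC[C@]3(C)C([O-])=CC2.[K+] | intermediate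
22 | C9=C10 enol triflate (10-OTf) of 20 | O1CCOC12C[C@]3(O[Si](CC)(CC)CC)[C@@H](C(C)C)CC[C@]3(C)C(OS(=O)(=O)C(F)(F)F)=CC2 | intermediate
23 | 7,7-ethylenedioxy-1-methyl-4-isopropyl-5-(triethylsilyloxy)bicyclo[5.3.0]dec-9-ene | O1CCOC12C[C@]3(O[Si](CC)(CC)CC)[C@@H](C(C)C)CC[C@]3(C)C=CC2 | intermediate
24 | 1-methyl-4-isopropyl-5-(triethylsilyloxy)bicyclo[5.3.0]dec-9-en-7-one (β,γ-enone) | O=C1C[C@]2(O[Si](CC)(CC)CC)[C@@H](C(C)C)CC[C@]2(C)C=CC1 | intermediate
25 | 1-methyl-4-isopropyl-5-(triethylsilyloxy)bicyclo[5.3.0]dec-8-en-7-one (conjugated enone) | O=C1C[C@]2(O[Si](CC)(CC)CC)[C@@H](C(C)C)CC[C@]2(C)CC=C1 | intermediate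
26 | 8-iodo derivative of 25 | O=C1C[C@]2(O[Si](CC)(CC)CC)[C@@H](C(C)C)CC[C@]2(C)CC=C1I | intermediate
27 | 1,8-dimethyl-4-isopropyl-5-(triethylsilyloxy)bicyclo[5.3.0]dec-8-en-7-one (5-O-triethylsilyl carot-8-en-7-one) | O=C1C[C@]2(O[Si](CC)(CC)CC)[C@@H](C(C)C)CC[C@]2(C)CC=C1C | intermediate
28 | 5-hydroxycarot-8-en-7-one (CH3, OH, iPr cis) | O=C1C[C@]2(O)[C@@H](C(C)C)CC[C@]2(C)CC=C1C | intermediate
29 | carot-8-ene-5,7-diol (7-OH trans to 5-OH) | O[C@@H]1C[C@]2(O)[C@@H](C(C)C)CC[C@]2(C)CC=C1C | intermediate
30 | 3,4-dimethoxybenzoyl chloride | COc1ccc(C(Cl)=O)cc1OC | starting material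
31 | CNP0196585.1: (1R,4R,5S,7R)-5-hydroxycarot-8-en-7-yl 3,4-dimethoxybenzoate | COc1ccc(C(=O)O[C@@H]2C[C@]3(O)[C@@H](C(C)C)CC[C@]3(C)CC=C2C)cc1OC | target

**Step count**

Total: 19 steps. Longest linear sequence: 18 steps (steps 1–7 and 9–19); step 8 is a one-step side branch.

**Steps most likely to fail**

1. Step 9. The cycloaddition may follow the normal polar orientation of an enol ether and join C5 to the acetoxy-bearing carbon instead of to the enone α-carbon. The crowded biradical may also revert or disproportionate by hydrogen transfer instead of closing, and the face anti to the isopropyl group may not be chosen cleanly. Fallback (non-photochemical ring construction, from 14 back to 28): MeLi in THF releases the lithium enolate of 14 regiospecifically, and allyl bromide alkylates C1 trans to the isopropyl group to give (2R,5R)-2-allyl-5-isopropyl-2-methylcyclopentanone F1. The lithium enolate of N-methoxy-N-methylacetamide adds to the C5 carbonyl from the face opposite isopropyl and methyl to give the β-hydroxy Weinreb amide F2. Isopropenylmagnesium bromide (11) converts this into the β-hydroxy dienone F3, and ring-closing metathesis (Grubbs II) closes the seven-membered ring at C8=C9 to give 28, from which steps 18 and 19 follow.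

2. Step 14. The acid needed to hydrolyse the dioxolane may also strip the tertiary silyl ether, after which retro-aldol cleavage or dehydration can follow. Migration of the alkene into conjugation may also stop at an equilibrium mixture. Fallback (give up the silyl ether early, from 23 back to 28): aqueous HCl in THF removes ketal and silyl group together and conjugates the alkene to give 5-hydroxy-1-methyl-4-isopropylbicyclo[5.3.0]dec-8-en-7-one F4. Iodine/pyridine gives the 8-iodo enone F5, and Negishi methylation (MeZnCl, Pd) gives 28 directly, so that step 17 is no longer needed.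

3. Step 17. Once the tertiary β-hydroxy enone is unmasked, retro-aldol cleavage of C5–C6 or loss of water may consume it before or during the directed reduction of step 18. Fallback (reduce and esterify before desilylation, from 27 back to 31): Luche reduction of 27 with the silyl ether in place should deliver hydride from the face away from the silyloxy group and give the C7 alcohol cis to it, F6. Mitsunobu esterification with 3,4-dimethoxybenzoic acid (PPh3, DIAD) inverts C7 and gives the silyl-protected ester F7, and HF·pyridine then gives 31.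

**Further compounds**

F1 | step 9 | (2R,5R)-2-allyl-5-isopropyl-2-methylcyclopentan-1-one | O=C1[C@@H](C(C)C)CC[C@]1(C)CC=C
F2 | step 9 | 2-[2-allyl-1-hydroxy-5-isopropyl-2-methylcyclopentyl]-N-methoxy-N-methylacetamide (OH, CH3, iPr cis) | CON(C)C(=O)C[C@]1(O)[C@@H](C(C)C)CC[C@]1(C)CC=C
F3 | step 9 | 1-[2-allyl-1-hydroxy-5-isopropyl-2-methylcyclopentyl]-3-methylbut-3-en-2-one (OH, CH3, iPr cis) | C=C(C)C(=O)C[C@]1(O)[C@@H](C(C)C)CC[C@]1(C)CC=C
F4 | step 14 | 5-hydroxy-1-methyl-4-isopropylbicyclo[5.3.0]dec-8-en-7-one (carotane locants) | O=C1C[C@]2(O)[C@@H](C(C)C)CC[C@]2(C)CC=C1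
F5 | step 14 | 5-hydroxy-8-iodo-1-methyl-4-isopropylbicyclo[5.3.0]dec-8-en-7-one | O=C1C[C@]2(O)[C@@H](C(C)C)CC[C@]2(C)CC=C1I
F6 | step 17 | 5-(triethylsilyloxy)carot-8-en-7-ol, 7-OH cis to 5-OSiEt3 | O[C@H]1C[C@]2(O[Si](CC)(CC)CC)[C@@H](C(C)C)CC[C@]2(C)CC=C1C
F7 | step 17 | 5-(triethylsilyloxy)carot-8-en-7-yl 3,4-dimethoxybenzoate, ester trans to 5-OSiEt3 | COc1ccc(C(=O)O[C@@H]2C[C@]3(O[Si](CC)(CC)CC)[C@@H](C(C)C)CC[C@]3(C)CC=C2C)cc1OC
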